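**Retrosynthetic overview**

1. Ring atoms are numbered C1=C10(C14 methyl), C2, C3, C4(C15 methyl)=C5, C6–OH, C7–isopropyl, C8–O-aroyl, C9. Target 24 ← 23 (desilylation) ← acyclic iodo-triene ester 21 by closure of the C3–C4 bond (9-BBN hydroboration, then B-alkyl Suzuki–Miyaura coupling).
2. Enabling feature: in the cyclodecadiene the 1,5-diene C5=C4(C15)–C3H2–C2H2–C1=C10 has both double bonds cis in the ring. C3 is a methylene homoallylic to C1=C10, so it can be the boron-bearing end of a hydroborated terminal Z diene. C4 is the methyl-bearing alkene carbon next to the C6 carbinol, so it can be a Z alkenyl iodide. The two cis alkenes fold the chain so that C3 and C4 can meet.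
3. 21 ← alcohol 16 + acid 19 (C8 ester); 16 ← epoxide 12 + Z dienyl metal from 13 (C9–C10 bond); 12 ← 8 by iodocarbonate cyclisation, which sets C8 syn to the C6 oxygen.
4. 8 ← (Z)-3-iodobut-2-enal 4 + E allylboronate 7 by catalytic asymmetric anti allylboration (C6–C7 bond; sets C6 and C7).
5. Both Z methyl alkenes (C6–C5=C4–C15 and C2–C1=C10–C14) are two copies of 4, made from but-2-yn-1-ol; C3 comes from a Wittig methylenation. Ring order: 1,3-dioxan-2-one (temporary) → oxirane (temporary) → ten-membered carbocycle; the benzene ring is bought.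

Key step: step 13

Assumption: (R)-TRIP is taken to direct the allyl group of 7 to the Re face of aldehyde 4, the sense recalled for its allyl- and crotylborations of aldehydes; if the sense is opposite with this aldehyde, (S)-TRIP is used and nothing else changes.

**Route**

Step 1
Reactants: 1 but-2-yn-1-ol
Product: 3 (2Z)-3-iodobut-2-en-1-ol, via sodium alkenylalanate 2 (not isolated)
Conditions: NaAlH2(OCH2CH2OMe)2, THF, 0 °C to rt; then I2, THF, −78 °C
Reagents that add atoms: iodine, II
Why: Hydroxyl-directed trans-hydroalumination delivers hydride to C2 and holds aluminium on C3 in a five-membered alkoxyalanate ring, so iodinolysis with retention should give only the Z iodoalkene (iodine cis to CH2OH).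

Step 2
Reactants: 3 (2Z)-3-iodobut-2-en-1-ol
Product: 4 (2Z)-3-iodobut-2-enal
Conditions: MnO2, CH2Cl2, rt, dark
Reagents that add atoms: none
Why: Heterogeneous allylic oxidation with MnO2 is neutral, stops at the aldehyde and should leave the Z iodoalkene unisomerised.

Step 3
Reactants: 5 3-methylbut-1-yne
Product: 6 4,4,5,5-tetramethyl-2-[(1E)-3-methylbut-1-en-1-yl]-1,3,2-dioxaborolane
Conditions: pinacolborane, Cp2Zr(H)Cl (5 mol%), Et3N (10 mol%), neat, 60 °C, sealed vessel
Reagents that add atoms: pinacolborane, [H]B1OC(C)(C)C(C)(C)O1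
Why: Cp2Zr(H)Cl-catalysed hydroboration of a terminal alkyne is a syn, anti-Markovnikov addition and should give the E alkenylboronate only.

Step 4
Reactants: 6 4,4,5,5-tetramethyl-2-[(1E)-3-methylbut-1-en-1-yl]-1,3,2-dioxaborolane
Product: 7 4,4,5,5-tetramethyl-2-[(2E)-4-methylpent-2-en-1-yl]-1,3,2-dioxaborolane
Conditions: ClCH2I, n-BuLi, THF, −78 °C to rt
Reagents that add atoms: chloroiodomethane, ClCI
Why: In this Matteson homologation chloromethyllithium, formed in the flask, adds to boron and the alkenyl group undergoes a 1,2-shift with loss of chloride and retention of the E geometry, which should give the E allylboronate.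

Step 5
Reactants: 4 (2Z)-3-iodobut-2-enal; 7 4,4,5,5-tetramethyl-2-[(2E)-4-methylpent-2-en-1-yl]-1,3,2-dioxaborolane
Product: 8 (2Z,4R,5R)-2-iodo-5-(propan-2-yl)hepta-2,6-dien-4-ol
Conditions: (R)-TRIP [(R)-3,3'-bis(2,4,6-triisopropylphenyl)-1,1'-binaphthyl-2,2'-diyl hydrogen phosphate, 5 mol%], 4 Å molecular sieves, toluene, −30 °C
Reagents that add atoms: none
Why: Chiral phosphoric acid-catalysed allylboration runs through a chair Zimmerman–Traxler transition state in which the E geometry of 7 places the isopropyl group equatorial and so sets the anti relation of C6–OH and C7–isopropyl, while the catalyst, bound to a boronate oxygen and the formyl hydrogen, should direct attack to the Re face of 4 and set 4R,5R.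

Step 6
Reactants: 8 (2Z,4R,5R)-2-iodo-5-(propan-2-yl)hepta-2,6-dien-4-ol
Product: 9 tert-butyl (2Z,4R,5R)-2-iodo-5-(propan-2-yl)hepta-2,6-dien-4-yl carbonate
Conditions: Boc2O, DMAP (cat.), MeCN, rt
Reagents that add atoms: di-tert-butyl dicarbonate, CC(C)(C)OC(=O)OC(=O)OC(C)(C)C
Why: DMAP-catalysed acylation of the secondary alcohol should give the tert-butyl carbonate that serves as the internal oxygen nucleophile of the next step.

Step 7
Reactants: 9 tert-butyl (2Z,4R,5R)-2-iodo-5-(propan-2-yl)hepta-2,6-dien-4-yl carbonate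
Product: 11 (2Z,4R,5S)-2-iodo-6-methyl-5-[(2S)-oxiran-2-yl]hept-2-en-4-ol, via iodocarbonate 10 (not isolated)
Conditions: IBr, toluene, −85 °C; then K2CO3, MeOH, rt
Reagents that add atoms: none
Why: Iodocarbonate cyclisation (iodonium formation at the terminal alkene, 6-exo attack of the carbonate carbonyl oxygen, loss of the tert-butyl group) should pass through a chair with the alkenyl, isopropyl and iodomethyl groups all equatorial, which sets C8 syn to the C6 oxygen and anti to the isopropyl group, and methanolysis of the cyclic carbonate then lets the C8 alkoxide displace iodide to give the epoxide without change at C8.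

Step 8
Reactants: 11 (2Z,4R,5S)-2-iodo-6-methyl-5-[(2S)-oxiran-2-yl]hept-2-en-4-ol
Product: 12 triethyl{[(2Z,4R,5R)-2-iodo-6-methyl-5-[(2S)-oxiran-2-yl]hept-2-en-4-yl]oxy}silane
Conditions: TESCl, imidazole, CH2Cl2, 0 °C to rt
Reagents that add atoms: chlorotriethylsilane, CC[Si](Cl)(CC)CC
Why: Silylation of the only free hydroxyl under standard imidazole conditions should protect C6–OH and keep it distinct from the C8 oxygen that is released later.

Step 9
Reactants: 4 (2Z)-3-iodobut-2-enal
Product: 13 (3Z)-4-iodopenta-1,3-diene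
Conditions: Ph3PCH3Br, KN(SiMe3)2, THF, 0 °C; then 4, −78 to 0 °C; product kept as an Et2O solution
Reagents that add atoms: methyltriphenylphosphonium bromide, C[P+](c1ccccc1)(c1ccccc1)c1ccccc1.[Br-]
Why: Wittig methylenation with the non-stabilised ylide converts the aldehyde into the terminal C2=C3 alkene and should not touch the trisubstituted Z iodoalkene.

Step 10
Reactants: 12 triethyl{[(2Z,4R,5R)-2-iodo-6-methyl-5-[(2S)-oxiran-2-yl]hept-2-en-4-yl]oxy}silane; 13 (3Z)-4-iodopenta-1,3-diene
Product: 16 (3Z,6R,7R,8R,9Z)-10-iodo-4-methyl-7-(propan-2-yl)-8-[(triethylsilyl)oxy]undeca-1,3,9-trien-6-ol, via dienyllithium 14 (not isolated), via dienylmagnesium bromide 15 (not isolated)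
Conditions: 13, t-BuLi (2 equiv), Et2O, −78 °C; MgBr2·OEt2, −78 to −40 °C; then CuI (10 mol%), 12, THF, −40 to −20 °C
Reagents that add atoms: none
Why: Iodine–lithium exchange and transmetalation to magnesium proceed with retention at the alkenyl carbon, and copper-catalysed SN2 opening of the terminal epoxide at its unsubstituted carbon C9 should give the homoallylic alcohol with the Z C10=C1 alkene and the C8 configuration intact.

Step 11
Reactants: 17 4-hydroxybenzoic acid
Product: 19 4-{[tri(propan-2-yl)silyl]oxy}benzoic acid, via bis-silyl ester 18 (not isolated)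
Conditions: TIPSCl (2.2 equiv), imidazole, DMF, rt; then AcOH/THF/H2O, rt
Reagents that add atoms: chlorotri(propan-2-yl)silane, CC(C)[Si](Cl)(C(C)C)C(C)C
Why: Exhaustive silylation followed by selective hydrolysis of the much more labile silyl ester should leave the base-tolerant aryl silyl ether and free the acid.

Step 12
Reactants: 16 (3Z,6R,7R,8R,9Z)-10-iodo-4-methyl-7-(propan-2-yl)-8-[(triethylsilyl)oxy]undeca-1,3,9-trien-6-ol; 19 4-{[tri(propan-2-yl)silyl]oxy}benzoic acid
Product: 21 (3Z,6R,7R,8R,9Z)-10-iodo-4-methyl-7-(propan-2-yl)-8-[(triethylsilyl)oxy]undeca-1,3,9-trien-6-yl 4-{[tri(propan-2-yl)silyl]oxy}benzoate, via mixed anhydride 20 (not isolated)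
Conditions: 19, 2,4,6-trichlorobenzoyl chloride, Et3N, THF, rt; then 16, DMAP, toluene, rt
Reagents that add atoms: none
Why: In this Yamaguchi esterification DMAP attacks the unhindered carbonyl of the mixed anhydride and the acylpyridinium ion acylates the hindered C8 hydroxyl, which should give the ester with retention at C8.

Step 13
Reactants: 21 (3Z,6R,7R,8R,9Z)-10-iodo-4-methyl-7-(propan-2-yl)-8-[(triethylsilyl)oxy]undeca-1,3,9-trien-6-yl 4-{[tri(propan-2-yl)silyl]oxy}benzoate
Product: 23 (1R,3Z,7Z,9S,10R)-3,7-dimethyl-10-(propan-2-yl)-9-[(triethylsilyl)oxy]cyclodeca-3,7-dien-1-yl 4-{[tri(propan-2-yl)silyl]oxy}benzoate, via alkylborane 22 (not isolated)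
Conditions: 9-BBN, THF, 0 °C to rt; then slow addition to Pd(dppf)Cl2 (20 mol%), AsPh3, K3PO4 (aq), THF/DMF, rt, 2 mM
Reagents that add atoms: none
Why: 9-BBN adds only to the monosubstituted C2=C3 bond of the Z diene (boron on C3; the trisubstituted C10=C1 and C4=C5 bonds are too hindered), and alkylborane 22 is then fed slowly to the catalyst, where oxidative addition of zerovalent palladium into the C4–I bond, phosphate-assisted transmetalation of the primary alkyl group from boron and reductive elimination form the C3–C4 bond. The closest known reaction type is the macrocyclising B-alkyl Suzuki–Miyaura coupling of a Z trisubstituted alkenyl iodide with a 9-BBN alkylborane made in the same flask. The ten-membered carbocycle closes by C(sp3)–C(sp2) reductive elimination from an eleven-membered alkyl(alkenyl) palladacycle of divalent palladium, with the C4=C5 bond ending inside the new ring. No stereocentre is formed: C6, C7 and C8 are not involved, and oxidative addition and reductive elimination go with retention, so the Z geometry at C4=C5 (C3 cis to C6) is carried over and the Z C10=C1 bond is untouched. The step needs chemoselective hydroboration, ring closure in preference to oligomerisation, and reductive elimination in preference to β-hydride elimination; the first is secured by C2=C3 being the only monosubstituted alkene, the second by high dilution together with the two cis alkenes and the branched C6–C8 segment, which fold the chain and bring C3 near C4, and the third by the wide-bite-angle dppf ligand with AsPh3.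

Step 14
Reactants: 23 (1R,3Z,7Z,9S,10R)-3,7-dimethyl-10-(propan-2-yl)-9-[(triethylsilyl)oxy]cyclodeca-3,7-dien-1-yl 4-{[tri(propan-2-yl)silyl]oxy}benzoate
Product: 24 (1R,3Z,7Z,9S,10S)-9-hydroxy-3,7-dimethyl-10-(propan-2-yl)cyclodeca-3,7-dien-1-yl 4-hydroxybenzoate
Conditions: Bu4NF, AcOH, THF, 0 °C to rt
Reagents that add atoms: none
Why: Fluoride-induced cleavage of both silyl ethers, buffered with acetic acid so that no free C6 alkoxide builds up, should release the allylic alcohol and the phenol without migration or loss of the C8 ester and without the acid that could trigger transannular cyclisation of the 1,5-diene.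

**Compound list**

1 | but-2-yn-1-ol | CC#CCO | starting material
2 | sodium 2,2-bis(2-methoxyethoxy)-3-methyl-2,5-dihydro-1,2-oxaluminol-2-uide (cyclic Z alkenylalanate) | CC1=CCO[Al-]1(OCCOC)OCCOC.[Na+] | intermediate
3 | (2Z)-3-iodobut-2-en-1-ol | C/C(I)=C/CO | intermediate
4 | (2Z)-3-iodobut-2-enal | C/C(I)=C/C=O | intermediate
5 | 3-methylbut-1-yne | CC(C)C#C | starting material
6 | 4,4,5,5-tetramethyl-2-[(1E)-3-methylbut-1-en-1-yl]-1,3,2-dioxaborolane | CC(C)/C=C/B1OC(C)(C)C(C)(C)O1 | intermediate
7 | 4,4,5,5-tetramethyl-2-[(2E)-4-methylpent-2-en-1-yl]-1,3,2-dioxaborolane | CC(C)/C=C/CB1OC(C)(C)C(C)(C)O1 | intermediate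
8 | (2Z,4R,5R)-2-iodo-5-(propan-2-yl)hepta-2,6-dien-4-ol | C/C(I)=C/[C@H](O)[C@H](C(C)C)C=C | intermediate
9 | tert-butyl (2Z,4R,5R)-2-iodo-5-(propan-2-yl)hepta-2,6-dien-4-yl carbonate | C/C(I)=C/[C@H](OC(=O)OC(C)(C)C)[C@H](C(C)C)C=C | intermediate
10 | (4S,5S,6R)-4-(iodomethyl)-6-[(1Z)-2-iodoprop-1-en-1-yl]-5-(propan-2-yl)-1,3-dioxan-2-one | C/C(I)=C/[C@@H]1OC(=O)O[C@H](CI)[C@H]1C(C)C | intermediate
11 | (2Z,4R,5S)-2-iodo-6-methyl-5-[(2S)-oxiran-2-yl]hept-2-en-4-ol | C/C(I)=C/[C@H](O)[C@H](C(C)C)[C@H]1CO1 | intermediate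
12 | triethyl{[(2Z,4R,5R)-2-iodo-6-methyl-5-[(2S)-oxiran-2-yl]hept-2-en-4-yl]oxy}silane | C/C(I)=C/[C@H](O[Si](CC)(CC)CC)[C@H](C(C)C)[C@H]1CO1 | intermediate
13 | (3Z)-4-iodopenta-1,3-diene | C/C(I)=C/C=C | intermediate
14 | (2E)-penta-2,4-dien-2-yllithium (lithium cis to the vinyl group) | C/C([Li])=C/C=C | intermediate
15 | bromo[(2Z)-penta-2,4-dien-2-yl]magnesium | C/C([Mg]Br)=C/C=C | intermediate
16 | (3Z,6R,7R,8R,9Z)-10-iodo-4-methyl-7-(propan-2-yl)-8-[(triethylsilyl)oxy]undeca-1,3,9-trien-6-ol | C/C(I)=C/[C@H](O[Si](CC)(CC)CC)[C@H](C(C)C)[C@H](O)C/C(C)=C\C=C | intermediate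
17 | 4-hydroxybenzoic acid | OC(=O)c1ccc(O)cc1 | starting material
18 | tri(propan-2-yl)silyl 4-{[tri(propan-2-yl)silyl]oxy}benzoate | CC(C)[Si](Oc1ccc(cc1)C(=O)O[Si](C(C)C)(C(C)C)C(C)C)(C(C)C)C(C)C | intermediate
19 | 4-{[tri(propan-2-yl)silyl]oxy}benzoic acid | CC(C)[Si](Oc1ccc(cc1)C(O)=O)(C(C)C)C(C)C | intermediate
20 | 2,4,6-trichlorobenzoic 4-{[tri(propan-2-yl)silyl]oxy}benzoic anhydride | CC(C)[Si](Oc1ccc(cc1)C(=O)OC(=O)c1c(Cl)cc(Cl)cc1Cl)(C(C)C)C(C)C | intermediate
21 | (3Z,6R,7R,8R,9Z)-10-iodo-4-methyl-7-(propan-2-yl)-8-[(triethylsilyl)oxy]undeca-1,3,9-trien-6-yl 4-{[tri(propan-2-yl)silyl]oxy}benzoate | C/C(I)=C/[C@H](O[Si](CC)(CC)CC)[C@H](C(C)C)[C@H](OC(=O)c1ccc(O[Si](C(C)C)(C(C)C)C(C)C)cc1)C/C(C)=C\C=C | intermediate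
22 | (3Z,6R,7R,8R,9Z)-1-(9-borabicyclo[3.3.1]nonan-9-yl)-10-iodo-4-methyl-7-(propan-2-yl)-8-[(triethylsilyl)oxy]undeca-3,9-dien-6-yl 4-{[tri(propan-2-yl)silyl]oxy}benzoate | C/C(I)=C/[C@H](O[Si](CC)(CC)CC)[C@H](C(C)C)[C@H](OC(=O)c1ccc(O[Si](C(C)C)(C(C)C)C(C)C)cc1)C/C(C)=C\CCB1C2CCCC1CCC2 | intermediate
23 | (1R,3Z,7Z,9S,10R)-3,7-dimethyl-10-(propan-2-yl)-9-[(triethylsilyl)oxy]cyclodeca-3,7-dien-1-yl 4-{[tri(propan-2-yl)silyl]oxy}benzoate | C/C1=C/[C@H](O[Si](CC)(CC)CC)[C@H](C(C)C)[C@H](OC(=O)c2ccc(O[Si](C(C)C)(C(C)C)C(C)C)cc2)C/C(C)=C\CC1 | intermediate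
24 | (1R,3Z,7Z,9S,10S)-9-hydroxy-3,7-dimethyl-10-(propan-2-yl)cyclodeca-3,7-dien-1-yl 4-hydroxybenzoate | C/C1=C/[C@H](O)[C@H](C(C)C)[C@H](OC(=O)c2ccc(O)cc2)C/C(C)=C\CC1 | target

**Step count and risks**

Total steps: 14. Longest linear sequence: 10 steps (steps 1, 2, 5, 6, 7, 8, 10, 12, 13, 14).

Steps most likely to fail:

1. Step 13. Intermolecular coupling to oligomers may outrun closure of the medium ring, and the alkylborane may be lost by protodeboronation or the alkylpalladium intermediate by β-hydride elimination before reductive elimination. The fallback is a nickel-catalysed reductive cross-electrophile ring closure at the same C3–C4 bond, which needs no organoboron species and no base. It sets out from 21: hydroboration with 9-BBN as in step 13, then oxidation with NaBO3·4H2O (THF/H2O), should give the primary alcohol (3Z,6R,7R,8R,9Z)-1-hydroxy-10-iodo-4-methyl-7-(propan-2-yl)-8-[(triethylsilyl)oxy]undeca-3,9-dien-6-yl 4-{[tri(propan-2-yl)silyl]oxy}benzoate F1. CBr4/PPh3 (CH2Cl2, 0 °C) should convert it into the bromide (3Z,6R,7R,8R,9Z)-1-bromo-10-iodo-4-methyl-7-(propan-2-yl)-8-[(triethylsilyl)oxy]undeca-3,9-dien-6-yl 4-{[tri(propan-2-yl)silyl]oxy}benzoate F2. Slow addition of F2 to NiBr2·diglyme, 4,4'-di-tert-butyl-2,2'-bipyridine, Mn powder and NaI in DMA should join the C3 radical formed from the bromide with the alkenylnickel species formed from the C4 iodide, with retention of the Z geometry, and the fallback comes back to the route at 23.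

2. Step 10. Iodine–metal exchange may occur between the dienylmagnesium or dienylcopper species and the C4 iodide of 12, and the metalated diene may isomerise or oligomerise before it reaches the epoxide. In the fallback the C4 iodide is used up before any organometallic nucleophile meets it, and the ring is then closed at C1=C10 by metathesis. It sets out from 12: Negishi coupling with commercial but-3-en-1-ylzinc bromide (Pd(dppf)Cl2, THF, rt) should give, with retention, the diene epoxide triethyl{[(3R,4S,5Z)-2,6-dimethyl-3-[(2S)-oxiran-2-yl]deca-5,9-dien-4-yl]oxy}silane F3. Commercial isopropenylmagnesium bromide with CuI (THF, −30 °C) should open the epoxide at C9 to the alcohol (4R,5R,6S,7Z)-2,8-dimethyl-5-(propan-2-yl)-6-[(triethylsilyl)oxy]dodeca-1,7,11-trien-4-ol F4. Yamaguchi esterification with 19 as in step 12 should give the ester (4R,5R,6S,7Z)-2,8-dimethyl-5-(propan-2-yl)-6-[(triethylsilyl)oxy]dodeca-1,7,11-trien-4-yl 4-{[tri(propan-2-yl)silyl]oxy}benzoate F5. Ring-closing metathesis of the monosubstituted and the 1,1-disubstituted alkene of F5 with the second-generation Hoveyda–Grubbs catalyst (toluene, 80 °C, 1 mM) should form the C1=C10 bond, cis because of the ring size, with loss of ethene, and the fallback comes back to the route at 23.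

3. Step 5. Acid-promoted Z to E isomerisation and decomposition of the β-iodoenal 4 before addition would carry the wrong alkene geometry forward and lower the yield. In the fallback the iodoalkene is made after the C6–C7 bond, from an alkyne, under the direction of the new carbinol. It sets out from 7: allylboration of commercial but-2-ynal under the conditions of step 5 (same chair transition state, same Re-face attack) should give the anti alcohol (3R,4R)-3-(propan-2-yl)hept-1-en-5-yn-4-ol F6. Hydroxyl-directed trans-hydroalumination with NaAlH2(OCH2CH2OMe)2 (THF, 0 °C to rt) and iodinolysis (I2, −78 °C), as in step 1, should place iodine on the distal alkyne carbon cis to the carbinol carbon, and the fallback comes back to the route at 8.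

**Further compounds**

F1 | step 13 | (3Z,6R,7R,8R,9Z)-1-hydroxy-10-iodo-4-methyl-7-(propan-2-yl)-8-[(triethylsilyl)oxy]undeca-3,9-dien-6-yl 4-{[tri(propan-2-yl)silyl]oxy}benzoate | C/C(I)=C/[C@H](O[Si](CC)(CC)CC)[C@H](C(C)C)[C@H](OC(=O)c1ccc(O[Si](C(C)C)(C(C)C)C(C)C)cc1)C/C(C)=C\CCO
F2 | step 13 | (3Z,6R,7R,8R,9Z)-1-bromo-10-iodo-4-methyl-7-(propan-2-yl)-8-[(triethylsilyl)oxy]undeca-3,9-dien-6-yl 4-{[tri(propan-2-yl)silyl]oxy}benzoate | C/C(I)=C/[C@H](O[Si](CC)(CC)CC)[C@H](C(C)C)[C@H](OC(=O)c1ccc(O[Si](C(C)C)(C(C)C)C(C)C)cc1)C/C(C)=C\CCBr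
F3 | step 10 | triethyl{[(3R,4S,5Z)-2,6-dimethyl-3-[(2S)-oxiran-2-yl]deca-5,9-dien-4-yl]oxy}silane | C/C(CCC=C)=C/[C@H](O[Si](CC)(CC)CC)[C@H](C(C)C)[C@H]1CO1
F4 | step 10 | (4R,5R,6S,7Z)-2,8-dimethyl-5-(propan-2-yl)-6-[(triethylsilyl)oxy]dodeca-1,7,11-trien-4-ol | C/C(CCC=C)=C/[C@H](O[Si](CC)(CC)CC)[C@H](C(C)C)[C@H](O)CC(C)=C
F5 | step 10 | (4R,5R,6S,7Z)-2,8-dimethyl-5-(propan-2-yl)-6-[(triethylsilyl)oxy]dodeca-1,7,11-trien-4-yl 4-{[tri(propan-2-yl)silyl]oxy}benzoate | C/C(CCC=C)=C/[C@H](O[Si](CC)(CC)CC)[C@H](C(C)C)[C@H](OC(=O)c1ccc(O[Si](C(C)C)(C(C)C)C(C)C)cc1)CC(C)=C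
F6 | step 5 | (3R,4R)-3-(propan-2-yl)hept-1-en-5-yn-4-ol | CC#C[C@H](O)[C@H](C(C)C)C=C
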